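**Retrosynthetic overview**

1. Locants: ring C1 (CH–OH), C2 (C–CH3), C3, C4, C5 (carries the side chain), C6; side chain C7 (=CH2), C8 (CH–O), C9, C10, C11. The C2–C3 oxirane on the cyclohexane ring is cis to the free C1 hydroxyl, so it is taken back to a hydroxyl-directed epoxidation of a C2=C3 olefin; the C10–C11 oxirane goes back to a reagent-controlled epoxidation and the three angelates to one acylation.
2. With C2=C3 in place, C4 is an allylic carbinol carbon bonded to the olefinic carbon C3. The ring bond C3–C4 is therefore an alkenyl–carbonyl bond, cut to a (Z)-alkenyl iodide (C3) and an aldehyde (C4) and rejoined by a Nozaki–Hiyama–Kishi cyclisation that makes the only carbocycle and the C4 stereocentre.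
3. The acyclic chain is cut at C5–C7: copper-catalysed opening of a (2S,3S)-epoxy alcohol (Sharpless; sets C5 and C6) by a 1-(silyloxyalkyl)vinyl Grignard reagent that brings C7–C11 with C8 already set (allylboration of 2-bromoacrolein, then cross-metathesis).
4. C1 and the Z-iodoalkene come from an asymmetric alkenylzinc addition to (Z)-3-iodo-2-methylprop-2-enal, made by anti-carbomagnesiation/iodination of propargyl alcohol.
5. Order of ring formation: cyclohexene (step 13), side-chain oxirane (step 16), ring oxirane (step 18).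

Key step: step 13

Remark: 2-bromoacrolein, (−)-Ipc2B(allyl) solution, (+)-MIB, angelic anhydride and the D-fructose-derived Shi ketone are taken as purchasable; the C4 outcome of step 13 is a prediction from a transition-state model, not a certainty.

**Route**

Step 1
Reactants: 1 2-bromoprop-2-enal (2-bromoacrolein)
Product: 2 (3S)-2-bromohexa-1,5-dien-3-ol
Conditions: (−)-Ipc2B(allyl), Et2O, −78 °C; then NaOH, H2O2, 0 °C → rt
Reagents that add atoms: (−)-B-allyldiisopinocampheylborane, C=CCB([C@@H]1C[C@@H]2C[C@H]([C@H]1C)C2(C)C)[C@@H]1C[C@@H]2C[C@H]([C@H]1C)C2(C)C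
Why: Brown allylboration through a chair six-membered transition state, in which the isopinocampheyl groups derived from (+)-α-pinene shield one aldehyde face so that, as with aryl and alkenyl aldehydes, the 3S carbinol (C8 of the target) should form with high enantioselectivity while the vinylic bromide is untouched.

Step 2
Reactants: 2 (3S)-2-bromohexa-1,5-dien-3-ol
Product: 3 {[(3S)-2-bromohexa-1,5-dien-3-yl]oxy}triethylsilane
Conditions: Et3SiCl, imidazole, CH2Cl2, 0 °C
Reagents that add atoms: chlorotriethylsilane, CC[Si](Cl)(CC)CC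
Why: Imidazole-promoted silyl ether formation should be clean for this unhindered secondary allylic alcohol and masks the hydroxyl for the organometallic chemistry of step 10.

Step 3
Reactants: 3 {[(3S)-2-bromohexa-1,5-dien-3-yl]oxy}triethylsilane
Product: 4 {[(3S)-2-bromo-6-methylhepta-1,5-dien-3-yl]oxy}triethylsilane
Conditions: 2-methylbut-2-ene (excess), second-generation Grubbs catalyst (5 mol %), CH2Cl2, 40 °C
Reagents that add atoms: 2-methylbut-2-ene, CC=C(C)C
Why: Olefin cross-metathesis in which only the monosubstituted olefin enters the catalytic cycle (the 1,1-disubstituted bromoalkene is too hindered and electron-poor), and excess 2-methylbut-2-ene should convert it into the trisubstituted prenyl-type olefin with loss of propene, no stereocentre being touched.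

Step 4
Reactants: 5 prop-2-yn-1-ol
Product: 7 (2Z)-3-iodo-2-methylprop-2-en-1-ol, via alkenylmagnesium alkoxide 6 (not isolated)
Conditions: MeMgBr (3 equiv), CuI (10 mol %), THF, −10 °C → rt; then I2, −78 → 0 °C
Reagents that add atoms: methylmagnesium bromide, C[Mg]Br; iodine, II
Why: Copper-catalysed anti-carbomagnesiation of a propargylic alkoxide followed by iodinolysis: methyl goes to C2 and magnesium to C3 inside a five-membered oxamagnesacycle, which fixes C3–Mg cis to the carbinol carbon, and iodine replaces magnesium with retention to give the Z iodide only.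

Step 5
Reactants: 7 (2Z)-3-iodo-2-methylprop-2-en-1-ol
Product: 8 (2Z)-3-iodo-2-methylprop-2-enal
Conditions: MnO2 (excess), CH2Cl2, rt, dark
Reagents that add atoms: none
Why: Allylic alcohol oxidation with MnO2 is neutral and heterogeneous, so the Z geometry of the iodoalkene should survive if the aldehyde is used at once.

Step 6
Reactants: 9 tert-butyldimethyl(prop-2-yn-1-yloxy)silane; 8 (2Z)-3-iodo-2-methylprop-2-enal
Product: 12 (1Z,3R,4E)-6-[(tert-butyldimethylsilyl)oxy]-1-iodo-2-methylhexa-1,4-dien-3-ol, via alkenylzirconocene chloride 10 (not isolated), via alkenylmethylzinc 11 (not isolated)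
Conditions: Cp2Zr(H)Cl, CH2Cl2, rt; Me2Zn, toluene, −78 °C; (+)-3-exo-morpholinoisoborneol [(+)-MIB] (10 mol %), then 8, −30 → 0 °C
Reagents that add atoms: none
Why: Hydrozirconation, zirconium-to-zinc transmetalation and amino-alcohol-catalysed asymmetric alkenylzinc addition: syn hydrozirconation gives the E-alkenyl metal, and the zinc aminoalkoxide formed from (+)-MIB and Me2Zn should direct it to the Re face of aldehyde 8 (the mirror image of the sense established for (−)-MIB), which sets C1 as 3R in 12.

Step 7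
Reactants: 12 (1Z,3R,4E)-6-[(tert-butyldimethylsilyl)oxy]-1-iodo-2-methylhexa-1,4-dien-3-ol
Product: 13 tert-butyl{[(2E,4R,5Z)-6-iodo-4-[(4-methoxyphenyl)methoxy]-5-methylhexa-2,5-dien-1-yl]oxy}dimethylsilane
Conditions: NaH, 4-methoxybenzyl chloride, Bu4NI (cat.), THF/DMF, 0 °C → rt
Reagents that add atoms: 4-methoxybenzyl chloride, COc1ccc(CCl)cc1
Why: Williamson etherification of the alkoxide with the benzylic chloride should give the PMB ether without touching the alkenyl iodide or the stereocentre.

Step 8
Reactants: 13 tert-butyl{[(2E,4R,5Z)-6-iodo-4-[(4-methoxyphenyl)methoxy]-5-methylhexa-2,5-dien-1-yl]oxy}dimethylsilane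
Product: 14 (2E,4R,5Z)-6-iodo-4-[(4-methoxyphenyl)methoxy]-5-methylhexa-2,5-dien-1-ol
Conditions: Bu4NF, THF, 0 °C
Reagents that add atoms: none
Why: Fluoride-mediated desilylation frees the primary allylic alcohol, the only silyl ether present.

Step 9
Reactants: 14 (2E,4R,5Z)-6-iodo-4-[(4-methoxyphenyl)methoxy]-5-methylhexa-2,5-dien-1-ol
Product: 15 {(2S,3S)-3-[(1S,2Z)-3-iodo-1-[(4-methoxyphenyl)methoxy]-2-methylprop-2-en-1-yl]oxiran-2-yl}methanol
Conditions: Ti(OiPr)4 (cat.), L-(+)-diethyl tartrate (cat.), t-BuOOH, 4 Å molecular sieves, CH2Cl2, −20 °C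
Reagents that add atoms: tert-butyl hydroperoxide, CC(C)(C)OO
Why: Sharpless asymmetric epoxidation, in which the complex of Ti(OiPr)4 with L-(+)-diethyl tartrate delivers oxygen to one face of the E allylic alcohol under reagent control to give the (2S,3S)-epoxy alcohol (C5 and C6), while the iodoalkene, not allylic to a free hydroxyl, is left alone.

Step 10
Reactants: 4 {[(3S)-2-bromo-6-methylhepta-1,5-dien-3-yl]oxy}triethylsilane; 15 {(2S,3S)-3-[(1S,2Z)-3-iodo-1-[(4-methoxyphenyl)methoxy]-2-methylprop-2-en-1-yl]oxiran-2-yl}methanol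
Product: 18 acyclic (Z)-iodoalkenyl 1,3-diol (C4 primary OH; C6 secondary OH; C5 alkenylated; C1 PMB ether; C8 TES ether), via alkenyllithium 16 (not isolated), via alkenylmagnesium bromide 17 (not isolated)
Conditions: 4 (2.5 equiv), t-BuLi (5 equiv), Et2O, −78 °C; MgBr2·OEt2, −78 → −40 °C; then 15, CuI (10 mol %), THF, −40 → −15 °C
Reagents that add atoms: none
Why: Copper-catalysed Grignard opening of a 2,3-epoxy alcohol, in which the organocopper formed from CuI and 17 attacks C5 (the oxirane carbon next to CH2O–Mg, the other one being shielded by the branched C1) with inversion, which sets C5 and gives the anti 1,3-diol while C6 keeps its configuration.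

Step 11
Reactants: 18 acyclic (Z)-iodoalkenyl 1,3-diol
Product: 19 tris-TES ether of 18 (C4–OTES; C6–OTES; C8–OTES)
Conditions: Et3SiOTf, 2,6-lutidine, CH2Cl2, −78 °C
Reagents that add atoms: triethylsilyl trifluoromethanesulfonate, CC[Si](CC)(CC)OS(=O)(=O)C(F)(F)F
Why: Silylation with a silyl triflate and a hindered pyridine base protects both hydroxyls, including the hindered C6 one, at low temperature.

Step 12
Reactants: 19 tris-TES ether
Product: 20 C4 aldehyde (C6–OTES; C8–OTES; C1–OPMB; Z-alkenyl iodide)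
Conditions: (COCl)2, DMSO, CH2Cl2, −78 → −40 °C; then i-Pr2NEt, −78 → 0 °C
Reagents that add atoms: none
Why: Swern oxidation applied directly to a primary triethylsilyl ether: the chlorosulfonium salt cleaves the less hindered primary O–Si bond and the alkoxysulfonium ion is oxidised to the aldehyde while the two secondary TES ethers stay, and low temperature with a hindered amine should keep the α-stereocentre C5 intact.

Step 13
Reactants: 20 C4 aldehyde
Product: 21 cyclohexenol (2-methylcyclohex-2-ene ring; C1–OPMB; C4–OH trans to the C5 side chain; C6–OTES)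
Conditions: CrCl2 (8 equiv), NiCl2 (2 mol % of the chromium), degassed DMSO, rt, 0.005 M
Reagents that add atoms: none
Why: Zerovalent nickel (formed from NiCl2 and CrCl2) inserts into the C3–I bond of 20, the alkenyl group is passed to trivalent chromium with retention of the Z geometry, and the alkenyl–CrCl2 species adds to the C4 aldehyde, so that C3–C4 forms and closes the cyclohexene in a 6-exo-trig mode (Nozaki–Hiyama–Kishi reaction). The closest known reaction type is the intramolecular Nozaki–Hiyama–Kishi cyclisation of alkenyl iodide–aldehydes to carbocyclic allylic alcohols. The one new stereocentre, C4, is controlled by the half-chair transition state in which the large C5 side chain is equatorial and C6–OTES therefore axial: an axial C4–O–Cr would be 1,3-diaxial to C6–OTES, so the alkoxide should sit equatorial, that is trans to the C5 substituent as in the target. The step needs chemoselectivity (only the aldehyde is attacked; silyl ethers, the PMB ether and the three other olefins are inert to divalent chromium and to the alkenylmetal) and configurational integrity at C5, which the neutral, non-basic medium and the high dilution secure. The Z iodide geometry fixed in step 4 is what lets C3 reach C4, and the product carries the C2=C3 olefin between the C1 and C4 oxygens, exactly where the directed epoxidation of step 18 needs it.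

Step 14
Reactants: 21 cyclohexenol
Product: 22 triol (C4–OH; C6–OH; C8–OH; C1–OPMB)
Conditions: Bu4NF, THF, 0 °C → rt
Reagents that add atoms: none
Why: Fluoride-mediated desilylation of both secondary TES ethers should give the triol, the PMB ether being stable to fluoride.

Step 15
Reactants: 22 triol
Product: 23 tri-angelate (C4–OAng; C6–OAng; C8–OAng; C1–OPMB)
Conditions: angelic anhydride, LiN(SiMe3)2, THF, −78 → 0 °C
Reagents that add atoms: angelic anhydride [(2Z)-2-methylbut-2-enoic anhydride], C/C=C(/C)C(=O)OC(=O)/C(C)=C\C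
Why: Acylation of lithium alkoxides with a carboxylic anhydride at low temperature avoids the nucleophilic catalysts that isomerise angelates to tiglates, so the three Z esters should be installed with retention of olefin geometry.

Step 16
Reactants: 23 tri-angelate
Product: 24 side-chain (10R)-epoxide (C10–C11 oxirane; C1–OPMB)
Conditions: D-fructose-derived Shi ketone (0.3 equiv), KHSO5 (as 2KHSO5·KHSO4·K2SO4), K2CO3, Bu4NHSO4, aq. Na2B4O7/Na2EDTA buffer, MeCN/dimethoxymethane, 0 °C
Reagents that add atoms: potassium peroxymonosulfate, [K+].[O-]S(=O)(=O)OO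
Why: Shi asymmetric epoxidation, in which the chiral dioxirane reacts fastest with the most electron-rich, trisubstituted C10=C11 olefin (the ring olefin is flanked by two allylic oxygens, the 1,1-disubstituted one by an allylic ester, the angelates are enoates) and should, through the spiro transition state, set C10 as R under reagent control.

Step 17
Reactants: 24 side-chain epoxide
Product: 25 C1 allylic alcohol (free C1–OH; three angelates; C10–C11 oxirane)
Conditions: DDQ, CH2Cl2/aq. KH2PO4–K2HPO4 buffer (pH 7), 0 °C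
Reagents that add atoms: none
Why: Oxidative cleavage of the PMB ether with DDQ (hydride abstraction, then hydrolysis of the oxocarbenium ion) runs at neutral pH, so esters and the oxirane should survive and no acyl migration from O6 to O1 is expected.

Step 18
Reactants: 25 C1 allylic alcohol
Product: 26 CNP0147918.1 (ring 1R,2R,3S,4R,5S,6R; side chain 8S,10R in the locants used here)
Conditions: VO(acac)2 (5 mol %), t-BuOOH, CH2Cl2, 0 °C → rt
Reagents that add atoms: tert-butyl hydroperoxide, CC(C)(C)OO
Why: Vanadium-catalysed hydroxyl-directed epoxidation, in which the C1 alkoxide binds the tert-butylperoxide complex formed from VO(acac)2 and delivers oxygen to the C2=C3 olefin on its own face, setting C2 and C3 cis to the C1 hydroxyl (anti to the C4 ester) and leaving the non-allylic olefins alone.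

**Compound list**

1 | 2-bromoprop-2-enal (2-bromoacrolein) | C=C(Br)C=O | starting material
2 | (3S)-2-bromohexa-1,5-dien-3-ol | C=C(Br)[C@H](CC=C)O | intermediate
3 | {[(3S)-2-bromohexa-1,5-dien-3-yl]oxy}triethylsilane | C=C(Br)[C@H](CC=C)O[Si](CC)(CC)CC | intermediate
4 | {[(3S)-2-bromo-6-methylhepta-1,5-dien-3-yl]oxy}triethylsilane (C7–C11 unit, C8 set) | C=C(Br)[C@H](CC=C(C)C)O[Si](CC)(CC)CC | intermediate
5 | prop-2-yn-1-ol (propargyl alcohol) | C#CCO | starting material
6 | bromomagnesium (2Z)-3-(bromomagnesio)-2-methylprop-2-en-1-olate | C/C(=C/[Mg]Br)CO[Mg]Br | intermediate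
7 | (2Z)-3-iodo-2-methylprop-2-en-1-ol | C/C(=C/I)CO | intermediate
8 | (2Z)-3-iodo-2-methylprop-2-enal | C/C(=C/I)C=O | intermediate
9 | tert-butyldimethyl(prop-2-yn-1-yloxy)silane | C#CCO[Si](C)(C)C(C)(C)C | starting material
10 | chloro{(1E)-3-[(tert-butyldimethylsilyl)oxy]prop-1-en-1-yl}bis(cyclopentadienyl)zirconium | CC(C)(C)[Si](C)(C)OC/C=C/[Zr](Cl)(C1C=CC=C1)C1C=CC=C1 | intermediate
11 | {(1E)-3-[(tert-butyldimethylsilyl)oxy]prop-1-en-1-yl}(methyl)zinc | CC(C)(C)[Si](C)(C)OC/C=C/[Zn]C | intermediate
12 | (1Z,3R,4E)-6-[(tert-butyldimethylsilyl)oxy]-1-iodo-2-methylhexa-1,4-dien-3-ol | CC(C)(C)[Si](C)(C)OC/C=C/[C@@H](O)/C(C)=C\I | intermediate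
13 | tert-butyl{[(2E,4R,5Z)-6-iodo-4-[(4-methoxyphenyl)methoxy]-5-methylhexa-2,5-dien-1-yl]oxy}dimethylsilane | CC(C)(C)[Si](C)(C)OC/C=C/[C@@H](OCc1ccc(OC)cc1)/C(C)=C\I | intermediate
14 | (2E,4R,5Z)-6-iodo-4-[(4-methoxyphenyl)methoxy]-5-methylhexa-2,5-dien-1-ol | OC/C=C/[C@@H](OCc1ccc(OC)cc1)/C(C)=C\I | intermediate
15 | {(2S,3S)-3-[(1S,2Z)-3-iodo-1-[(4-methoxyphenyl)methoxy]-2-methylprop-2-en-1-yl]oxiran-2-yl}methanol | OC[C@@H]1O[C@H]1[C@@H](OCc2ccc(OC)cc2)/C(C)=C\I | intermediate
16 | [(3S)-6-methyl-3-(triethylsilyloxy)hepta-1,5-dien-2-yl]lithium | [Li]C(=C)[C@H](CC=C(C)C)O[Si](CC)(CC)CC | intermediate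
17 | bromo[(3S)-6-methyl-3-(triethylsilyloxy)hepta-1,5-dien-2-yl]magnesium | Br[Mg]C(=C)[C@H](CC=C(C)C)O[Si](CC)(CC)CC | intermediate
18 | acyclic (Z)-iodoalkenyl 1,3-diol: HOCH2(C4)–C5H[C7(=CH2)–C8H(OTES)–CH2CH=CMe2]–C6H(OH)–C1H(OPMB)–C2(CH3)=C3H–I; C1, C5, C6, C8 configured as in 26 (C5/C6 anti and C6/C1 anti in the extended chain) | C=C([C@H](CO)[C@@H](O)[C@@H](OCc1ccc(OC)cc1)/C(C)=C\I)[C@H](CC=C(C)C)O[Si](CC)(CC)CC | intermediate
19 | tris-TES ether of 18 (C4–OTES, C6–OTES, C8–OTES; C1–OPMB; stereocentres as in 18) | C=C([C@H](CO[Si](CC)(CC)CC)[C@@H](O[Si](CC)(CC)CC)[C@@H](OCc1ccc(OC)cc1)/C(C)=C\I)[C@H](CC=C(C)C)O[Si](CC)(CC)CC | intermediate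
20 | C4 aldehyde: OHC(C4)–C5H(side chain)–C6H(OTES)–C1H(OPMB)–C2(CH3)=C3H–I (Z); stereocentres as in 18 | C=C([C@H](C=O)[C@@H](O[Si](CC)(CC)CC)[C@@H](OCc1ccc(OC)cc1)/C(C)=C\I)[C@H](CC=C(C)C)O[Si](CC)(CC)CC | intermediate
21 | cyclohexenol: 2-methylcyclohex-2-ene ring with C1–OPMB, C4–OH, C5 side chain [C7(=CH2)–C8H(OTES)–CH2CH=CMe2], C6–OTES; C1-, C5- and C6-substituents mutually cis, C4–OH trans to the C5 side chain; absolute configuration as in 26 | C=C([C@H]1[C@@H](O[Si](CC)(CC)CC)[C@@H](OCc2ccc(OC)cc2)C(C)=C[C@@H]1O)[C@H](CC=C(C)C)O[Si](CC)(CC)CC | intermediate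
22 | triol: as 21 with free C6–OH and C8–OH (C4–OH, C6–OH, C8–OH; C1–OPMB) | C=C([C@H]1[C@@H](O)[C@@H](OCc2ccc(OC)cc2)C(C)=C[C@@H]1O)[C@H](CC=C(C)C)O | intermediate
23 | tri-angelate: as 22 with (2Z)-2-methylbut-2-enoates at O4, O6 and O8; C1–OPMB | C=C([C@H]1[C@@H](OC(=O)/C(C)=C\C)[C@@H](OCc2ccc(OC)cc2)C(C)=C[C@@H]1OC(=O)/C(C)=C\C)[C@H](CC=C(C)C)OC(=O)/C(C)=C\C | intermediate
24 | side-chain epoxide: as 23 with a (10R)-configured C10–C11 oxirane | C=C([C@H]1[C@@H](OC(=O)/C(C)=C\C)[C@@H](OCc2ccc(OC)cc2)C(C)=C[C@@H]1OC(=O)/C(C)=C\C)[C@H](C[C@H]1OC1(C)C)OC(=O)/C(C)=C\C | intermediate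
25 | C1 allylic alcohol: as 24 with free C1–OH (cis to C6–OAng) | C=C([C@H]1[C@@H](OC(=O)/C(C)=C\C)[C@@H](O)C(C)=C[C@@H]1OC(=O)/C(C)=C\C)[C@H](C[C@H]1OC1(C)C)OC(=O)/C(C)=C\C | intermediate
26 | CNP0147918.1: ring (1R,2R,3S,4R,5S,6R) with C2–C3 oxirane cis to C1–OH, angelates at O4, O6 and O8, (8S), (10R)-C10–C11 oxirane | C=C([C@H]1[C@@H](OC(=O)/C(C)=C\C)[C@@H](O)[C@@]2(C)O[C@H]2[C@@H]1OC(=O)/C(C)=C\C)[C@H](C[C@H]1OC1(C)C)OC(=O)/C(C)=C\C | target

**Step count and risks**

Total step count: 18 (steps 1–3 make the side-chain bromide; steps 4–18 are the main line). Longest linear sequence: 15 steps (steps 4 to 18, from prop-2-yn-1-ol).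

Steps most likely to fail:

Step 13 (ring closure). The alkenylchromium may add to the C4 aldehyde with poor or reversed facial selectivity: the model with an equatorial side chain competes with one that relieves allylic strain at C1. A slow closure may also let C5 epimerise. Fallback: C4 is set by invertive esterification instead of by the cyclisation. It sets out from aldehyde 20 and returns at 23. The closure is run as before and the C4-epimeric cyclohexenol F1 (C4–OH cis to the C5 side chain) is carried on. Mitsunobu esterification with angelic acid (PPh3, diisopropyl azodicarboxylate, toluene, 0 °C) inverts C4 and should give the C4 angelate bis-TES ether F2. HF·pyridine/pyridine in THF removes both silyl groups to give the C4-monoangelate diol F3, and acylation of F3 under the conditions of step 15 gives 23.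

Step 10 (epoxide opening). Copper-mediated coupling or halogen–metal exchange at the alkenyl iodide may compete with opening of the oxirane; attack at C6, or β-elimination of the silyloxy group from the alkenylmetal, are further losses. Fallback: the iodoalkene is built only after the copper step. It sets out from bromide 4 (as its Grignard reagent 17) and returns at 19. (E)-But-2-ene-1,4-diol is mono-protected (NaH, 4-methoxybenzyl chloride) to (2E)-4-[(4-methoxyphenyl)methoxy]but-2-en-1-ol F4, and Sharpless epoxidation with L-(+)-diethyl tartrate gives the (2S,3S)-epoxy alcohol F5. Opening of F5 with 17 and catalytic CuI gives the iodide-free 1,3-diol F6, and Et3SiOTf/2,6-lutidine its tris-TES ether F7. DDQ frees the C1 primary alcohol F8, and Dess–Martin periodinane gives the C1 aldehyde F9. Felkin–Anh-controlled addition of ethynylmagnesium bromide gives the propargylic alcohol F10. Anti-carbomagnesiation/iodination as in step 4 (MeMgBr, CuI; I2) gives the (Z)-iodoalkenyl C1 alcohol F11, and NaH/4-methoxybenzyl chloride converts F11 into 19.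

Step 15 (tris-angeloylation). The angeloyl groups may isomerise from Z to E (tiglates) during acyl transfer, or the hindered C6 hydroxyl may be acylated incompletely. Fallback: the Z olefins are built on the esters by Still–Gennari olefination. It sets out from triol 22 and returns at 23. Esterification of 22 with 2-[bis(2,2,2-trifluoroethoxy)phosphoryl]propanoic acid (N,N'-diisopropylcarbodiimide, 4-(dimethylamino)pyridine, CH2Cl2) gives the tris(phosphonopropanoate) F12. Treatment of F12 with KN(SiMe3)2, 18-crown-6 and acetaldehyde in THF at −78 °C should give the three (2Z)-2-methylbut-2-enoates, that is 23.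

**Further compounds**

F1 | step 13 | C4-epimeric cyclohexenol (4-epi-21; C4–OH cis to the C5 side chain) | C=C([C@H]1[C@@H](O[Si](CC)(CC)CC)[C@@H](OCc2ccc(OC)cc2)C(C)=C[C@H]1O)[C@H](CC=C(C)C)O[Si](CC)(CC)CC
F2 | step 13 | C4 angelate bis-TES ether (C4 inverted to the configuration of 23; C6–OTES, C8–OTES) | C=C([C@H]1[C@@H](O[Si](CC)(CC)CC)[C@@H](OCc2ccc(OC)cc2)C(C)=C[C@@H]1OC(=O)/C(C)=C\C)[C@H](CC=C(C)C)O[Si](CC)(CC)CC
F3 | step 13 | C4-monoangelate diol (free C6–OH and C8–OH) | C=C([C@H]1[C@@H](O)[C@@H](OCc2ccc(OC)cc2)C(C)=C[C@@H]1OC(=O)/C(C)=C\C)[C@H](CC=C(C)C)O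
F4 | step 10 | (2E)-4-[(4-methoxyphenyl)methoxy]but-2-en-1-ol | OC/C=C/COCc1ccc(OC)cc1
F5 | step 10 | {(2S,3S)-3-{[(4-methoxyphenyl)methoxy]methyl}oxiran-2-yl}methanol | OC[C@@H]1O[C@H]1COCc2ccc(OC)cc2
F6 | step 10 | iodide-free 1,3-diol (C4H2OH, C6H–OH, C5 alkenylated, C1 as CH2OPMB) | C=C([C@H](CO)[C@@H](O)COCc1ccc(OC)cc1)[C@H](CC=C(C)C)O[Si](CC)(CC)CC
F7 | step 10 | tris-TES ether of F6 | C=C([C@H](CO[Si](CC)(CC)CC)[C@@H](O[Si](CC)(CC)CC)COCc1ccc(OC)cc1)[C@H](CC=C(C)C)O[Si](CC)(CC)CC
F8 | step 10 | C1 primary alcohol (PMB removed from F7) | C=C([C@H](CO[Si](CC)(CC)CC)[C@@H](O[Si](CC)(CC)CC)CO)[C@H](CC=C(C)C)O[Si](CC)(CC)CC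
F9 | step 10 | C1 aldehyde | C=C([C@H](CO[Si](CC)(CC)CC)[C@@H](O[Si](CC)(CC)CC)C=O)[C@H](CC=C(C)C)O[Si](CC)(CC)CC
F10 | step 10 | C1 propargylic alcohol (ethynyl adduct, C1 as in 26) | C=C([C@H](CO[Si](CC)(CC)CC)[C@@H](O[Si](CC)(CC)CC)[C@@H](O)C#C)[C@H](CC=C(C)C)O[Si](CC)(CC)CC
F11 | step 10 | (Z)-iodoalkenyl C1 alcohol (19 without the PMB group) | C=C([C@H](CO[Si](CC)(CC)CC)[C@@H](O[Si](CC)(CC)CC)[C@@H](O)/C(C)=C\I)[C@H](CC=C(C)C)O[Si](CC)(CC)CC
F12 | step 15 | tris{2-[bis(2,2,2-trifluoroethoxy)phosphoryl]propanoate} of triol 22 | C=C([C@H]1[C@@H](OC(=O)C(C)P(=O)(OCC(F)(F)F)OCC(F)(F)F)[C@@H](OCc2ccc(OC)cc2)C(C)=C[C@@H]1OC(=O)C(C)P(=O)(OCC(F)(F)F)OCC(F)(F)F)[C@H](CC=C(C)C)OC(=O)C(C)P(=O)(OCC(F)(F)F)OCC(F)(F)F
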